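## Retrosynthetic overview

1. The target comes from its 7-hydroxy methyl ester by saponification and acetylation of the axial C7–OH (labdane numbering C1–C20 is used throughout).
2. Key disconnection C9–C10: one radical cascade on a monocyclic ring A precursor with an O–N bond at C7 forms ring B, the C10 quaternary centre and the C8=C17 methylene (O-radical, 1,5-hydrogen shift from C10–H, 6-endo closure on C9, copper-mediated loss of a C17 hydrogen).
3. C7–C8: asymmetric alkenylzinc addition of a C8–C17 alkyne ester (C13 set by catalytic asymmetric conjugate addition to methyl crotonate) to a ring A acetaldehyde, then Mitsunobu O–N installation.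
4. Ring A aldehyde: annulation of isobutyraldehyde with ethyl vinyl ketone, CBS reduction, Claisen chirality transfer (C5), directed hydrogenation (C10–H).
5. Ring order: ring A first (step 1), ring B last (step 8).

Assumption: the ligand enantiomers named in steps 5 and 6 are taken to give the stated senses (3S; Re-face addition); if a test run shows the reverse, the antipodal ligand is used.

## Route

Step 1
Reactants: 1 2-methylpropanal; 2 pent-1-en-3-one
Product: 3 2,4,4-trimethylcyclohex-2-en-1-one
Conditions: H2SO4 (cat.), toluene, 45 °C then reflux (Dean–Stark)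
Reagents that add atoms: none
Why: Acid-catalysed Michael addition of the aldehyde enol to the enone followed by intramolecular aldol condensation (Robinson-type annulation) is the standard one-pot entry to 4,4-dialkylcyclohex-2-enones and creates no stereocentre.

Step 2
Reactants: 3 2,4,4-trimethylcyclohex-2-en-1-one
Product: 4 (1R)-2,4,4-trimethylcyclohex-2-en-1-ol
Conditions: (S)-2-methyl-CBS-oxazaborolidine (10 mol %), BH3·SMe2, THF, −20 °C; aq. NH4Cl
Reagents that add atoms: none
Why: Corey–Bakshi–Shibata reduction, in which the α-methyl-substituted alkene arm acts as the large group so that the (S)-catalyst delivers hydride to give the (R)-allylic alcohol (the later C1), as is usual for 2-substituted cyclohexenones.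

Step 3
Reactants: 4 (1R)-2,4,4-trimethylcyclohex-2-en-1-ol; 5 ethoxyethene
Product: 7 2-[(1S)-2,6,6-trimethylcyclohex-2-en-1-yl]acetaldehyde, via allyl vinyl ether 6 (not isolated)
Conditions: Hg(OAc)2 (10 mol %), excess 5, reflux; evaporate; xylene, 190 °C (sealed tube)
Reagents that add atoms: none
Why: Vinyl ether exchange followed by Claisen rearrangement through a chair-like transition state transfers the C–O chirality suprafacially to carbon, so the CH2CHO arm arrives on the face that carried oxygen and sets C5 next to the gem-dimethyl carbon while leaving the C1=C10 alkene.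

Step 4
Reactants: 7 2-[(1S)-2,6,6-trimethylcyclohex-2-en-1-yl]acetaldehyde
Product: 8 2-[(1R,6S)-2,2,6-trimethylcyclohexyl]acetaldehyde
Conditions: H2 (1 atm), [Ir(cod)(PCy3)(py)]PF6 (5 mol %), CH2Cl2, 0 °C to rt
Reagents that add atoms: none
Why: Carbonyl-directed homogeneous hydrogenation (Crabtree type), in which the cationic iridium binds the aldehyde oxygen and delivers H2 to the alkene face syn to the CH2CHO arm, so that C10–H ends cis to that arm (methyl trans), the geometry the later 1,5-hydrogen shift needs; the C10 configuration itself is erased in step 8.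

Step 5
Reactants: 9 5-bromopent-2-yne; 10 methyl (2E)-but-2-enoate
Product: 12 methyl (3S)-3-methyloct-6-ynoate, via Grignard reagent 11 (not isolated)
Conditions: Mg, Et2O, rt; CuI (2 mol %), (R)-Tol-BINAP (3 mol %), t-BuOMe, −40 °C, then 10; 1 M HCl
Reagents that add atoms: none
Why: Copper-catalysed asymmetric conjugate addition of a Grignard reagent to an (E)-enoate, in which the chiral copper–bisphosphine complex differentiates the enoate faces and sets C13 (S) while the internal alkyne is inert.

Step 6
Reactants: 12 methyl (3S)-3-methyloct-6-ynoate; 8 2-[(1R,6S)-2,2,6-trimethylcyclohexyl]acetaldehyde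
Product: 15 methyl (3S,6E,8S)-8-hydroxy-3,7-dimethyl-9-[(1R,6S)-2,2,6-trimethylcyclohexyl]non-6-enoate, via alkenylzirconocene 13 (not isolated), via alkenylzinc 14 (not isolated)
Conditions: Cp2Zr(H)Cl, CH2Cl2, rt; Me2Zn, toluene, −65 °C; (+)-MIB [(2R)-3-exo-morpholinoisoborneol] (10 mol %), then 8, −30 to 0 °C; aq. NH4Cl
Reagents that add atoms: none
Why: Hydrozirconation, zinc transmetalation and aldehyde alkenylation, in which syn Zr–H addition puts zirconium on the methyl-bearing alkyne carbon so that the new C7–C8 bond is trans to C11 (E-trisubstituted alkene) and the amino alcohol ligand steers the alkenylzinc to the Re face of the aldehyde to give the (8S)-carbinol (C7) under reagent control.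

Step 7
Reactants: 15 methyl (3S,6E,8S)-8-hydroxy-3,7-dimethyl-9-[(1R,6S)-2,2,6-trimethylcyclohexyl]non-6-enoate
Product: 16 methyl (3S,6E,8R)-8-[(1,3-dioxoisoindolin-2-yl)oxy]-3,7-dimethyl-9-[(1R,6S)-2,2,6-trimethylcyclohexyl]non-6-enoate
Conditions: N-hydroxyphthalimide, PPh3, DIAD, THF, 0 °C to rt
Reagents that add atoms: N-hydroxyphthalimide, ON1C(=O)c2ccccc2C1=O
Why: Mitsunobu reaction, in which the acidic N-hydroxyphthalimide displaces the activated secondary alcohol by SN2 with inversion and so gives the N-alkoxyphthalimide with the C7 configuration of the target.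

Step 8
Reactants: 16 methyl (3S,6E,8R)-8-[(1,3-dioxoisoindolin-2-yl)oxy]-3,7-dimethyl-9-[(1R,6S)-2,2,6-trimethylcyclohexyl]non-6-enoate
Product: 20 methyl (3S)-5-[(1R,3R,4aS,8aS)-3-hydroxy-5,5,8a-trimethyl-2-methylidenedecahydronaphthalen-1-yl]-3-methylpentanoate, via alkoxyl radical 17 (not isolated), via ring A tertiary radical 18 (not isolated), via bicyclic tertiary radical 19 (not isolated)
Conditions: fac-Ir(ppy)3 [tris(2-phenylpyridinato)iridium] (1 mol %), Cu(O2CC7H15)2 [copper bis(2-ethylhexanoate)] (20 mol %), CH2Cl2 (0.01 M), blue LEDs (450 nm), rt, Ar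
Reagents that add atoms: none
Why: Proposed new method: excited Ir(ppy)3 reduces the N–O bond to alkoxyl radical 17, which abstracts the only δ-hydrogen (C10–H, six-membered transition state) to give tertiary radical 18, the same type of intermediate as in titanocene- or Mn(OAc)3/Cu(OAc)2-mediated polyene cyclizations, and 18 closes 6-endo on C9 through a chair with the (E)-alkene so that ring B is trans-fused (10S), C11 is equatorial (9R) and the untouched C7–OH is axial, after which radical 19 is oxidized by divalent copper with β-hydrogen loss from the freely rotating C17 methyl to the exocyclic alkene while tetravalent iridium reoxidizes monovalent copper; the closest known reactions are δ-C–H functionalization through N-alkoxyphthalimide-derived alkoxyl radicals and copper-terminated oxidative radical polyene cyclizations.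

Step 9
Reactants: 20 methyl (3S)-5-[(1R,3R,4aS,8aS)-3-hydroxy-5,5,8a-trimethyl-2-methylidenedecahydronaphthalen-1-yl]-3-methylpentanoate
Product: 21 (3S)-5-[(1R,3R,4aS,8aS)-3-hydroxy-5,5,8a-trimethyl-2-methylidenedecahydronaphthalen-1-yl]-3-methylpentanoic acid
Conditions: LiOH·H2O, THF/MeOH/H2O, rt; then 1 M HCl
Reagents that add atoms: lithium hydroxide, [Li+].[OH-]
Why: Saponification of the unhindered methyl ester, which touches no stereocentre because none is α to the carbonyl.

Step 10
Reactants: 21 (3S)-5-[(1R,3R,4aS,8aS)-3-hydroxy-5,5,8a-trimethyl-2-methylidenedecahydronaphthalen-1-yl]-3-methylpentanoic acid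
Product: 23 (3S)-5-[(1R,3R,4aS,8aS)-3-(acetyloxy)-5,5,8a-trimethyl-2-methylidenedecahydronaphthalen-1-yl]-3-methylpentanoic acid, via mixed anhydride 22 (not isolated)
Conditions: Ac2O, pyridine, DMAP (cat.), CH2Cl2, rt; then H2O/THF
Reagents that add atoms: acetic anhydride, CC(=O)OC(C)=O
Why: DMAP-catalysed acetylation esterifies the axial allylic C7–OH with retention, and the mixed anhydride formed at the carboxyl group is hydrolysed back to the free acid on aqueous work-up.

## Compound list

1 | 2-methylpropanal (isobutyraldehyde) | CC(C)C=O | starting material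
2 | pent-1-en-3-one (ethyl vinyl ketone) | CCC(=O)C=C | starting material
3 | 2,4,4-trimethylcyclohex-2-en-1-one | CC1=CC(C)(C)CCC1=O | intermediate
4 | (1R)-2,4,4-trimethylcyclohex-2-en-1-ol | O[C@@H]1CCC(C)(C)C=C1C | intermediate
5 | ethoxyethene (ethyl vinyl ether) | C=COCC | starting material
6 | (6R)-6-(ethenyloxy)-1,3,3-trimethylcyclohex-1-ene | C=CO[C@@H]1CCC(C)(C)C=C1C | intermediate (not isolated)
7 | 2-[(1S)-2,6,6-trimethylcyclohex-2-en-1-yl]acetaldehyde | O=CC[C@@H]1C(C)=CCCC1(C)C | intermediate
8 | 2-[(1R,6S)-2,2,6-trimethylcyclohexyl]acetaldehyde (arm and ring methyl trans) | O=CC[C@@H]1[C@@H](C)CCCC1(C)C | intermediate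
9 | 5-bromopent-2-yne | CC#CCCBr | starting material
10 | methyl (2E)-but-2-enoate (methyl crotonate) | C/C=C/C(=O)OC | starting material
11 | pent-3-yn-1-ylmagnesium bromide | CC#CCC[Mg]Br | intermediate (not isolated)
12 | methyl (3S)-3-methyloct-6-ynoate | COC(=O)C[C@@H](C)CCC#CC | intermediate
13 | methyl (3S,6E)-7-[chlorobis(cyclopentadienyl)zirconio]-3-methyloct-6-enoate | COC(=O)C[C@@H](C)CC/C=C(C)/[Zr](Cl)(C1C=CC=C1)C1C=CC=C1 | intermediate (not isolated)
14 | methyl (3S,6E)-3-methyl-7-(methylzincio)oct-6-enoate | COC(=O)C[C@@H](C)CC/C=C(C)/[Zn]C | intermediate (not isolated)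
15 | methyl (3S,6E,8S)-8-hydroxy-3,7-dimethyl-9-[(1R,6S)-2,2,6-trimethylcyclohexyl]non-6-enoate | COC(=O)C[C@@H](C)CC/C=C(C)/[C@@H](O)C[C@@H]1[C@@H](C)CCCC1(C)C | intermediate
16 | methyl (3S,6E,8R)-8-[(1,3-dioxoisoindolin-2-yl)oxy]-3,7-dimethyl-9-[(1R,6S)-2,2,6-trimethylcyclohexyl]non-6-enoate | COC(=O)C[C@@H](C)CC/C=C(C)/[C@H](ON1C(=O)c2ccccc2C1=O)C[C@@H]1[C@@H](C)CCCC1(C)C | intermediate
17 | alkoxyl radical: 16 without the phthalimido group, unpaired electron on the C7 oxygen | COC(=O)C[C@@H](C)CC/C=C(C)/[C@H]([O])C[C@@H]1[C@@H](C)CCCC1(C)C | intermediate (not isolated)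
18 | ring A tertiary radical: C7–OH restored, unpaired electron on C10 (ring carbon bearing the methyl), C5, C7 and C13 as in 16 | COC(=O)C[C@@H](C)CC/C=C(C)/[C@H](O)C[C@@H]1[C](C)CCCC1(C)C | intermediate (not isolated)
19 | bicyclic tertiary radical: trans-decalin of 20 with a C8 methyl in place of the methylidene and the unpaired electron on C8 | C[C]1[C@H](O)C[C@H]2C(C)(C)CCC[C@]2(C)[C@H]1CC[C@H](C)CC(=O)OC | intermediate (not isolated)
20 | methyl (3S)-5-[(1R,3R,4aS,8aS)-3-hydroxy-5,5,8a-trimethyl-2-methylidenedecahydronaphthalen-1-yl]-3-methylpentanoate | C=C1[C@H](O)C[C@H]2C(C)(C)CCC[C@]2(C)[C@H]1CC[C@H](C)CC(=O)OC | intermediate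
21 | (3S)-5-[(1R,3R,4aS,8aS)-3-hydroxy-5,5,8a-trimethyl-2-methylidenedecahydronaphthalen-1-yl]-3-methylpentanoic acid | C=C1[C@H](O)C[C@H]2C(C)(C)CCC[C@]2(C)[C@H]1CC[C@H](C)CC(=O)O | intermediate
22 | acetic (3S)-5-[(1R,3R,4aS,8aS)-3-(acetyloxy)-5,5,8a-trimethyl-2-methylidenedecahydronaphthalen-1-yl]-3-methylpentanoic anhydride | C=C1[C@H](OC(C)=O)C[C@H]2C(C)(C)CCC[C@]2(C)[C@H]1CC[C@H](C)CC(=O)OC(C)=O | intermediate (not isolated)
23 | (3S)-5-[(1R,3R,4aS,8aS)-3-(acetyloxy)-5,5,8a-trimethyl-2-methylidenedecahydronaphthalen-1-yl]-3-methylpentanoic acid (CNP0156001.2) | C=C1[C@H](OC(C)=O)C[C@H]2C(C)(C)CCC[C@]2(C)[C@H]1CC[C@H](C)CC(=O)O | target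

## Step count and risks

Total steps: 10. Longest linear sequence: 9 steps (1–4, then 6–10); step 5 is a one-step branch.

**Step 8 (radical cascade).** The main dangers are that copper intercepts radical 18 before it cyclizes, or that the termination gives alkene mixtures. The fallback makes the same C10 radical by metal-hydride hydrogen-atom transfer to a ring alkene in place of the hydrogen shift to oxygen. It sets out from unsaturated aldehyde 7 (together with 12) and comes back to the route at 23. Alkenylation of 7 as in step 6, but with (−)-MIB for Si-face addition, gives methyl (3S,6E,8R)-8-hydroxy-3,7-dimethyl-9-[(1S)-2,6,6-trimethylcyclohex-2-en-1-yl]non-6-enoate F5, which already has the target configuration at C7. LiOH then gives (3S,6E,8R)-8-hydroxy-3,7-dimethyl-9-[(1S)-2,6,6-trimethylcyclohex-2-en-1-yl]non-6-enoic acid F6, and Ac2O/pyridine gives (3S,6E,8R)-8-(acetyloxy)-3,7-dimethyl-9-[(1S)-2,6,6-trimethylcyclohex-2-en-1-yl]non-6-enoic acid F7, an isomer of the target. A cobalt-hydride cycloisomerization (Co(salen)Cl, that is chloro[N,N′-bis(3,5-di-tert-butylsalicylidene)ethane-1,2-diaminato]cobalt, with catalytic PhSiH3 in benzene) adds a hydrogen atom to C1 of the ring alkene. The C10 radical closes on C9 as in step 8, and the cobalt takes back a C17 hydrogen to give 23 directly. This variant is less selective in where the hydride attacks, so it is the second choice.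

**Step 4 (directed hydrogenation).** If the aldehyde does not steer the iridium catalyst, the cis isomer forms and cannot undergo the later hydrogen shift. The fallback uses a hydroxyl directing group; it sets out from 7 and comes back at 8. NaBH4 reduces 7 to 2-[(1S)-2,6,6-trimethylcyclohex-2-en-1-yl]ethan-1-ol F1. Hydroxyl-directed hydrogenation with [Ir(cod)(PCy3)(py)]PF6 gives 2-[(1R,6S)-2,2,6-trimethylcyclohexyl]ethan-1-ol F2, and Dess–Martin oxidation returns aldehyde 8.

**Step 7 (allylic Mitsunobu).** SN2′ attack or elimination could erode yield and configuration at C7. The fallback forms the O–N bond on oxygen so that C7 is never substituted; it sets out from 8 and 12 and comes back at 16. Step 6 run with (−)-MIB gives methyl (3S,6E,8R)-8-hydroxy-3,7-dimethyl-9-[(1R,6S)-2,2,6-trimethylcyclohexyl]non-6-enoate F3. Its potassium alkoxide (KH, THF, 0 °C) is aminated on oxygen with 3,3-di-tert-butyloxaziridine to methyl (3S,6E,8R)-8-(aminooxy)-3,7-dimethyl-9-[(1R,6S)-2,2,6-trimethylcyclohexyl]non-6-enoate F4. Condensation with phthalic anhydride (toluene, reflux) closes the imide and gives 16 with retention at C7.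

## Further compounds

F1 | step 4 | 2-[(1S)-2,6,6-trimethylcyclohex-2-en-1-yl]ethan-1-ol | OCC[C@@H]1C(C)=CCCC1(C)C
F2 | step 4 | 2-[(1R,6S)-2,2,6-trimethylcyclohexyl]ethan-1-ol | OCC[C@@H]1[C@@H](C)CCCC1(C)C
F3 | step 7 | methyl (3S,6E,8R)-8-hydroxy-3,7-dimethyl-9-[(1R,6S)-2,2,6-trimethylcyclohexyl]non-6-enoate | COC(=O)C[C@@H](C)CC/C=C(C)/[C@H](O)C[C@@H]1[C@@H](C)CCCC1(C)C
F4 | step 7 | methyl (3S,6E,8R)-8-(aminooxy)-3,7-dimethyl-9-[(1R,6S)-2,2,6-trimethylcyclohexyl]non-6-enoate | COC(=O)C[C@@H](C)CC/C=C(C)/[C@H](ON)C[C@@H]1[C@@H](C)CCCC1(C)C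
F5 | step 8 | methyl (3S,6E,8R)-8-hydroxy-3,7-dimethyl-9-[(1S)-2,6,6-trimethylcyclohex-2-en-1-yl]non-6-enoate | COC(=O)C[C@@H](C)CC/C=C(C)/[C@H](O)C[C@@H]1C(C)=CCCC1(C)C
F6 | step 8 | (3S,6E,8R)-8-hydroxy-3,7-dimethyl-9-[(1S)-2,6,6-trimethylcyclohex-2-en-1-yl]non-6-enoic acid | OC(=O)C[C@@H](C)CC/C=C(C)/[C@H](O)C[C@@H]1C(C)=CCCC1(C)C
F7 | step 8 | (3S,6E,8R)-8-(acetyloxy)-3,7-dimethyl-9-[(1S)-2,6,6-trimethylcyclohex-2-en-1-yl]non-6-enoic acid | OC(=O)C[C@@H](C)CC/C=C(C)/[C@H](OC(C)=O)C[C@@H]1C(C)=CCCC1(C)C
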